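## Retrosynthetic overview

1. C12–C13 is cut last: Negishi coupling of the zinc reagent from iodide 30 with 2-(trimethylsilyl)ethyl (Z)-3-iodobut-2-enoate fixes the 13Z enoic acid; the 2β-acetate comes from a final silyl-to-acetyl exchange.
2. Iodide 30 goes back to β-keto ester 23: C12 by one-carbon homologation of C11, C17 by methylenation of the C8 ketone, C9 by equilibration of the β-keto ester, 5α-H by hydrogenation of a Δ5 bond.
3. The route rests on one feature: the quaternary C10 at the ring A/ring B fusion is allylic to C5=C6 in a Δ5 precursor of ring B, so an oxygen on C6 can hand its configuration to C10 while C9–C10 is made. This is done by Ireland–Claisen contraction of lactone 16 (breaks C6–O, forms C9–C10, closes ring B).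
4. Lactone 16 comes from aldehyde 7 and the bis(silyl) dienol ether of methyl acetoacetate by an enantioselective vinylogous aldol (sets C6), ketalisation and lactonisation.
5. Ring A is carried in from ketoisophorone (C2 set by asymmetric transfer hydrogenation); ring B is the only ring formed (step 11).

Key step: step 11

Remarks
- Numbering: the lactone carbons and all bicyclic compounds carry labdane numbers (rings C1–C10, C11 on C9, C17 on C8, two methyls on C4, one on C10); α is the face opposite the 10β-methyl. TBS = tert-butyldimethylsilyl, TBSO = its ether.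
- Assumption: the sense of induction in steps 1 and 8 follows aryl ketone and aryl aldehyde behaviour, with the alkenyl group in the place of aryl; if either proves opposite, the antipodal ligand is used and nothing else changes.

## Route

Step 1
Reactants: 1 ketoisophorone (2,6,6-trimethylcyclohex-2-ene-1,4-dione)
Product: 2 (4R)-4-hydroxy-2,6,6-trimethylcyclohex-2-en-1-one
Conditions: RuCl(p-cymene)[(R,R)-TsDPEN] (1 mol%), KOtBu (2 mol%), iPrOH, 25 °C
Reagents that add atoms: none
Why: Noyori asymmetric transfer hydrogenation should reduce only the less hindered C4 carbonyl (between CH= and CH2, not the one between C(Me)= and CMe2), and the (R,R)-ligand is expected to give the (4R)-carbinol, which becomes C2 of the target.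

Step 2
Reactants: 2 (4R)-4-hydroxy-2,6,6-trimethylcyclohex-2-en-1-one
Product: 3 (4R)-4-TBSO-2,6,6-trimethylcyclohex-2-en-1-one
Conditions: TBSCl, imidazole, DMF, 25 °C
Reagents that add atoms: tert-butyldimethylsilyl chloride, CC(C)(C)[Si](C)(C)Cl
Why: Standard silylation of an unhindered secondary alcohol, giving an ether that survives bases, hydrides and palladium chemistry.

Step 3
Reactants: 3 (4R)-4-TBSO-2,6,6-trimethylcyclohex-2-en-1-one
Product: 4 (4S)-4-TBSO-2,2,6-trimethylcyclohexan-1-one (mixture of epimers at ring C6)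
Conditions: H2 (1 bar), Pd/C, EtOAc, 25 °C
Reagents that add atoms: none
Why: Heterogeneous hydrogenation saturates the enone C=C; the new methyl-bearing centre need not be controlled because it becomes sp2 in step 4, and the carbinol descriptor changes from R to S only through CIP priorities.

Step 4
Reactants: 4 (4S)-4-TBSO-2,2,6-trimethylcyclohexan-1-one
Product: 6 (4S)-4-TBSO-2,6,6-trimethylcyclohex-1-en-1-yl trifluoromethanesulfonate, via lithium enolate 5 (not isolated)
Conditions: LiN(iPr)2, THF, −78 → 0 °C; PhNTf2, 0 → 25 °C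
Reagents that add atoms: N-phenylbis(trifluoromethanesulfonimide), O=S(=O)(N(c1ccccc1)S(=O)(=O)C(F)(F)F)C(F)(F)F; lithium diisopropylamide, [Li+].CC(C)[N-]C(C)C (lithium held only in 5)
Why: The ketone has a single α-hydrogen, so deprotonation can give only the tetrasubstituted enolate, which is O-sulfonylated to the enol triflate.

Step 5
Reactants: 6 (4S)-4-TBSO-2,6,6-trimethylcyclohex-1-en-1-yl trifluoromethanesulfonate
Product: 7 (4S)-4-TBSO-2,6,6-trimethylcyclohex-1-ene-1-carbaldehyde
Conditions: Pd(PPh3)4 (5 mol%), CO (3 bar), Bu3SnH (slow addition), LiCl, THF, 50 °C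
Reagents that add atoms: carbon monoxide, [C-]#[O+]
Why: Stille-type reductive carbonylation of an alkenyl triflate (oxidative addition, CO insertion, hydride transfer from tin); slow hydride addition under CO pressure should keep direct reduction of the hindered alkenylpalladium behind acyl formation.

Step 6
Reactants: 8 methyl acetoacetate
Product: 9 methyl 3-(trimethylsilyloxy)but-2-enoate
Conditions: Me3SiCl, Et3N, hexane, 25 °C
Reagents that add atoms: chlorotrimethylsilane, C[Si](C)(C)Cl
Why: Soft enolisation and O-silylation of the β-keto ester gives the silyl enol ether.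

Step 7
Reactants: 9 methyl 3-(trimethylsilyloxy)but-2-enoate
Product: 11 1-methoxy-1,3-bis(trimethylsilyloxy)buta-1,3-diene (Chan's diene), via lithium dienolate 10 (not isolated)
Conditions: LiN(iPr)2, THF, −78 °C; Me3SiCl, −78 → 0 °C
Reagents that add atoms: chlorotrimethylsilane, C[Si](C)(C)Cl; lithium diisopropylamide, [Li+].CC(C)[N-]C(C)C (lithium held only in 10)
Why: γ-Deprotonation of the vinylogous ester and O-silylation of the dienolate gives the bis(silyl) dienol ether, a vinylogous Mukaiyama nucleophile.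

Step 8
Reactants: 7 (4S)-4-TBSO-2,6,6-trimethylcyclohex-1-ene-1-carbaldehyde; 11 1-methoxy-1,3-bis(trimethylsilyloxy)buta-1,3-diene
Product: 13 methyl (5S)-5-[(4S)-4-TBSO-2,6,6-trimethylcyclohex-1-en-1-yl]-5-hydroxy-3-oxopentanoate, via silylated aldol adduct 12 (not isolated)
Conditions: Ti(OiPr)4 (10 mol%), (S)-BINOL (10 mol%), 4 Å molecular sieves, THF, −78 → 0 °C; then PPTS, MeOH, 0 °C
Reagents that add atoms: none
Why: In this catalytic enantioselective vinylogous Mukaiyama aldol the diene reacts at its terminal carbon and the titanium–BINOL complex selects the aldehyde face, so the new carbinol (C6) should be S; the C2 silyl ether is too remote to interfere, and a minor C6 epimer would be a separable diastereomer.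

Step 9
Reactants: 13 methyl (5S)-5-[(4S)-4-TBSO-2,6,6-trimethylcyclohex-1-en-1-yl]-5-hydroxy-3-oxopentanoate
Product: 14 methyl 2-{2-[(2S)-2-[(4S)-4-TBSO-2,6,6-trimethylcyclohex-1-en-1-yl]-2-(trimethylsilyloxy)ethyl]-1,3-dioxolan-2-yl}acetate
Conditions: Me3SiOCH2CH2OSiMe3 (3 equiv), Me3SiOTf (5 mol%), CH2Cl2, −78 → −30 °C; pyridine quench
Reagents that add atoms: 1,2-bis(trimethylsilyloxy)ethane, C[Si](C)(C)OCCO[Si](C)(C)C
Why: Noyori ketalisation under aprotic silyl triflate catalysis converts the C8 ketone into the dioxolane and caps the carbinol as its trimethylsilyl ether, so the acid-labile allylic C6–O bond never meets a protic acid.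

Step 10
Reactants: 14 methyl 2-{2-[(2S)-2-[(4S)-4-TBSO-2,6,6-trimethylcyclohex-1-en-1-yl]-2-(trimethylsilyloxy)ethyl]-1,3-dioxolan-2-yl}acetate
Product: 16 (7S)-7-[(4S)-4-TBSO-2,6,6-trimethylcyclohex-1-en-1-yl]-1,4,8-trioxaspiro[4.5]decan-9-one, via hydroxy acid 15 (not isolated)
Conditions: LiOH, THF/MeOH/H2O, 0 → 25 °C; 1 M HCl to pH 4–5 at 0 °C; then EDC·HCl, DMAP (cat.), CH2Cl2, 25 °C
Reagents that add atoms: lithium hydroxide, [Li+].[OH-]
Why: Saponification (which also removes the labile trimethylsilyl ether) and carbodiimide lactonisation close the six-membered lactone O–C11(=O)–C9–C8(ketal)–C7–C6 by 6-exo-trig acyl substitution without acid and without touching a stereocentre.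

Step 11
Reactants: 16 (7S)-7-[(4S)-4-TBSO-2,6,6-trimethylcyclohex-1-en-1-yl]-1,4,8-trioxaspiro[4.5]decan-9-one
Product: 19 2β-TBSO-8,8-(ethylenedioxy)-4,4,10β-trimethyl-Δ5-octalin-9α-carboxylic acid, via silyl ketene acetal 17 (not isolated), via trimethylsilyl ester 18 (not isolated)
Conditions: LiN(iPr)2 (1.5 equiv), Me3SiCl/Et3N (premixed, 4 equiv), THF, −78 °C (16 added last); warm to 25 °C; toluene, 105 °C; then 5% aq. citric acid, THF, 0 °C
Reagents that add atoms: chlorotrimethylsilane, C[Si](C)(C)Cl (silicon held only in 17 and 18, lost on work-up)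
Why: Deprotonation at C9 in the presence of Me3SiCl traps the lactone enolate at once as cyclic silyl ketene acetal 17, which on heating undergoes a suprafacial [3,3] sigmatropic shift that breaks C6–O and forms C9–C10, giving silyl ester 18 and, after hydrolysis, acid 19. The closest known reaction type is the Ireland–Claisen ring contraction of alkenyl-substituted lactones to cycloalkene carboxylic acids. Ring B (C5–C6–C7–C8–C9–C10) closes by this pericyclic contraction of the six-membered lactone through a bicyclo[2.2.2]octene-like boat transition state, the only one the lactone ring allows. C10 is set by C6: oxygen leaves and carbon arrives on the same face of the C6–C5=C10 allyl unit, so the (6S)-lactone delivers C9 to the face of C10 that leaves the methyl group β, whatever the remote 2β-silyl ether would prefer. C9 is set by the ring-fixed ketene acetal geometry and the boat arrangement, which place the carboxyl trans to the C10 methyl (9α-CO2H), the epimer that is corrected in step 14. The step needs O-silylation to outrun β-elimination of a ketal oxygen and needs complete 1,3-chirality transfer; the first is secured by the internal Me3SiCl quench at −78 °C, the second by the rigid tether.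

Step 12
Reactants: 19 2β-TBSO-8,8-(ethylenedioxy)-4,4,10β-trimethyl-Δ5-octalin-9α-carboxylic acid
Product: 20 methyl 2β-TBSO-8,8-(ethylenedioxy)-4,4,10β-trimethyl-Δ5-octalin-9α-carboxylate
Conditions: Me3SiCHN2, MeOH/toluene, 0 → 25 °C
Reagents that add atoms: (trimethylsilyl)diazomethane, C[Si](C)(C)C=[N+]=[N-] (supplies the ester methyl carbon)
Why: Diazoalkane O-methylation works on hindered acids under neutral conditions, and the ester is needed because the carboxyl must later survive next to the C8 ketone, where a free β-keto acid would decarboxylate.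

Step 13
Reactants: 20 methyl 2β-TBSO-8,8-(ethylenedioxy)-4,4,10β-trimethyl-Δ5-octalin-9α-carboxylate
Product: 21 methyl 2β-TBSO-8,8-(ethylenedioxy)-4,4,10β-trimethyl-5α-decalin-9α-carboxylate
Conditions: H2 (20 bar), [Ir(cod)(PCy3)(py)]PF6 (10 mol%), CH2Cl2, 25 °C
Reagents that add atoms: none
Why: Crabtree hydrogenation handles hindered trisubstituted alkenes and is directed by coordinating carbonyl groups; the 9α-ester sits on the α-face and the β-face is screened by the 10β- and 4β-methyl groups and the 2β-silyl ether, so both hydrogens should add from the α-face and set 5α-H (trans-decalin).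

Step 14
Reactants: 21 methyl 2β-TBSO-8,8-(ethylenedioxy)-4,4,10β-trimethyl-5α-decalin-9α-carboxylate
Product: 23 methyl 2β-TBSO-4,4,10β-trimethyl-8-oxo-5α-decalin-9β-carboxylate, via 9-epi keto ester 22 (not isolated)
Conditions: PPTS, acetone/H2O (10:1), 56 °C; then Et3N (cat.), CH2Cl2, 25 °C
Reagents that add atoms: water, O
Why: Acetal hydrolysis unmasks the C8 ketone, and the now doubly activated C9–H should epimerise through the enol to the β-keto ester with the equatorial 9β-ester (9α-H), the configuration of the target.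

Step 15
Reactants: 23 methyl 2β-TBSO-4,4,10β-trimethyl-8-oxo-5α-decalin-9β-carboxylate
Product: 24 methyl 2β-TBSO-4,4,10β-trimethyl-8-methylene-5α-decalin-9β-carboxylate
Conditions: Zn, CH2Br2, TiCl4 (pre-formed reagent), THF/CH2Cl2, 0 → 25 °C
Reagents that add atoms: dibromomethane, BrCBr
Why: Takai–Lombardo methylenation uses a non-basic zinc–titanium methylene donor that converts ketones into 1,1-disubstituted alkenes in the presence of esters and without deprotonating the acidic C9–H, which a phosphorus ylide would simply remove.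

Step 16
Reactants: 24 methyl 2β-TBSO-4,4,10β-trimethyl-8-methylene-5α-decalin-9β-carboxylate
Product: 25 [2β-TBSO-4,4,10β-trimethyl-8-methylene-5α-decalin-9β-yl]methanol
Conditions: LiAlH4, Et2O, 0 °C
Reagents that add atoms: none
Why: Hydride reduction of the ester to the primary alcohol (C11) leaves the silyl ether and the isolated alkene untouched and removes the acidity of C9–H.

Step 17
Reactants: 25 [2β-TBSO-4,4,10β-trimethyl-8-methylene-5α-decalin-9β-yl]methanol
Product: 26 2β-TBSO-4,4,10β-trimethyl-8-methylene-5α-decalin-9β-carbaldehyde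
Conditions: (nPr4N)RuO4 (5 mol%), N-methylmorpholine N-oxide, 4 Å molecular sieves, CH2Cl2, 25 °C
Reagents that add atoms: none
Why: Ley–Griffith oxidation stops at the aldehyde under neutral conditions, which should neither move the C8=C17 bond into conjugation nor epimerise C9.

Step 18
Reactants: 26 2β-TBSO-4,4,10β-trimethyl-8-methylene-5α-decalin-9β-carbaldehyde
Product: 27 9β-(2-methoxyvinyl)-2β-TBSO-4,4,10β-trimethyl-8-methylene-5α-decalin (E/Z mixture)
Conditions: Ph3P(CH2OMe)Cl, KN(SiMe3)2, THF, 0 °C; then 26, −78 → 0 °C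
Reagents that add atoms: (methoxymethyl)triphenylphosphonium chloride, COC[P+](c1ccccc1)(c1ccccc1)c1ccccc1.[Cl-]
Why: Wittig methoxymethylenation adds the C12 carbon; at −78 °C addition of the ylide to the aldehyde should be faster than deprotonation at C9.

Step 19
Reactants: 27 9β-(2-methoxyvinyl)-2β-TBSO-4,4,10β-trimethyl-8-methylene-5α-decalin
Product: 28 2-[2β-TBSO-4,4,10β-trimethyl-8-methylene-5α-decalin-9β-yl]acetaldehyde
Conditions: 1 M aq. HCl, THF, 25 °C (short contact)
Reagents that add atoms: water, O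
Why: Dilute-acid hydrolysis of the enol ether completes the one-carbon homologation under conditions that a secondary silyl ether and the exocyclic alkene should tolerate, and C9 is no longer α to a carbonyl.

Step 20
Reactants: 28 2-[2β-TBSO-4,4,10β-trimethyl-8-methylene-5α-decalin-9β-yl]acetaldehyde
Product: 29 2-[2β-TBSO-4,4,10β-trimethyl-8-methylene-5α-decalin-9β-yl]ethanol
Conditions: NaBH4, MeOH, 0 °C
Reagents that add atoms: none
Why: Borohydride reduces the aldehyde chemoselectively to the primary C12 alcohol.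

Step 21
Reactants: 29 2-[2β-TBSO-4,4,10β-trimethyl-8-methylene-5α-decalin-9β-yl]ethanol
Product: 30 9β-(2-iodoethyl)-2β-TBSO-4,4,10β-trimethyl-8-methylene-5α-decalin
Conditions: PPh3, I2, imidazole, CH2Cl2, 0 → 25 °C
Reagents that add atoms: iodine, II
Why: Appel-type iodination is an SN2 displacement of the alkoxyphosphonium ion at the unhindered primary C12.

Step 22
Reactants: 31 but-2-ynoic acid
Product: 32 (Z)-3-iodobut-2-enoic acid
Conditions: NaI, AcOH, 110 °C
Reagents that add atoms: sodium iodide, [Na+].[I-]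
Why: Conjugate hydroiodination of the ynoic acid (iodide at C3, anti protonation at C2) gives the Z isomer with iodine cis to the carboxyl.

Step 23
Reactants: 32 (Z)-3-iodobut-2-enoic acid
Product: 33 2-(trimethylsilyl)ethyl (Z)-3-iodobut-2-enoate
Conditions: Me3SiCH2CH2OH, EDC·HCl, DMAP (5 mol%), CH2Cl2, 0 °C
Reagents that add atoms: 2-(trimethylsilyl)ethanol, C[Si](C)(C)CCO
Why: Steglich esterification at 0 °C keeps the alkene geometry and installs an ester that fluoride removes later without touching an acetate-free late intermediate.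

Step 24
Reactants: 30 9β-(2-iodoethyl)-2β-TBSO-4,4,10β-trimethyl-8-methylene-5α-decalin; 33 2-(trimethylsilyl)ethyl (Z)-3-iodobut-2-enoate
Product: 35 2-(trimethylsilyl)ethyl (13Z)-2β-TBSO-labda-8(17),13-dien-15-oate, via alkylzinc iodide 34 (not isolated)
Conditions: Zn dust (activated), LiCl, THF, 40 °C; then 33, Pd(PPh3)4 (5 mol%), THF, 25 → 45 °C
Reagents that add atoms: zinc, [Zn] (held only in 34)
Why: In this Negishi coupling, oxidative addition of zerovalent palladium to the alkenyl iodide and reductive elimination both go with retention, so C12 ends cis to the ester (13Z); ester, silyl ether and exocyclic alkene are inert to the organozinc.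

Step 25
Reactants: 35 2-(trimethylsilyl)ethyl (13Z)-2β-TBSO-labda-8(17),13-dien-15-oate
Product: 36 (13Z)-2β-hydroxylabda-8(17),13-dien-15-oic acid
Conditions: Bu4NF (4 equiv), THF, 25 → 50 °C; aq. NH4Cl
Reagents that add atoms: none
Why: Fluoride cleaves the Si–O bond of the silyl ether and fragments the 2-(trimethylsilyl)ethyl ester (loss of ethene) in one operation, with no acid that could move the C8=C17 bond.

Step 26
Reactants: 36 (13Z)-2β-hydroxylabda-8(17),13-dien-15-oic acid
Product: 38 (13Z)-2β-acetoxylabda-8(17),13-dien-15-oic acid, via mixed anhydride 37 (not isolated)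
Conditions: Ac2O, pyridine, DMAP, 25 °C; then H2O/THF, NaHCO3; acidify to pH 3–4
Reagents that add atoms: acetic anhydride, CC(=O)OC(C)=O
Why: DMAP-catalysed acetylation esterifies the hindered axial 2β-hydroxyl, and the mixed carboxylic–acetic anhydride formed at C15 is hydrolysed in the aqueous work-up, which leaves the secondary acetate intact.

## Compound list

1 | ketoisophorone | CC1=CC(=O)CC(C)(C)C1=O | starting material
2 | (4R)-4-hydroxy-2,6,6-trimethylcyclohex-2-en-1-one | CC1=C[C@H](O)CC(C)(C)C1=O | intermediate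
3 | (4R)-4-TBSO-2,6,6-trimethylcyclohex-2-en-1-one | CC1=C[C@H](O[Si](C)(C)C(C)(C)C)CC(C)(C)C1=O | intermediate
4 | (4S)-4-TBSO-2,2,6-trimethylcyclohexan-1-one (epimers at ring C6) | CC1C[C@H](O[Si](C)(C)C(C)(C)C)CC(C)(C)C1=O | intermediate
5 | lithium (4S)-4-TBSO-2,6,6-trimethylcyclohex-1-en-1-olate | [Li+].[O-]C1=C(C)C[C@H](O[Si](C)(C)C(C)(C)C)CC1(C)C | intermediate
6 | (4S)-4-TBSO-2,6,6-trimethylcyclohex-1-en-1-yl trifluoromethanesulfonate | FC(F)(F)S(=O)(=O)OC1=C(C)C[C@H](O[Si](C)(C)C(C)(C)C)CC1(C)C | intermediate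
7 | (4S)-4-TBSO-2,6,6-trimethylcyclohex-1-ene-1-carbaldehyde | O=CC1=C(C)C[C@H](O[Si](C)(C)C(C)(C)C)CC1(C)C | intermediate
8 | methyl acetoacetate | CC(=O)CC(=O)OC | starting material
9 | methyl 3-(trimethylsilyloxy)but-2-enoate | COC(=O)C=C(C)O[Si](C)(C)C | intermediate
10 | lithium 1-methoxy-3-(trimethylsilyloxy)buta-1,3-dien-1-olate | [Li+].[O-]C(OC)=CC(=C)O[Si](C)(C)C | intermediate
11 | 1-methoxy-1,3-bis(trimethylsilyloxy)buta-1,3-diene | COC(O[Si](C)(C)C)=CC(=C)O[Si](C)(C)C | intermediate
12 | methyl (5S)-5-[(4S)-4-TBSO-2,6,6-trimethylcyclohex-1-en-1-yl]-3,5-bis(trimethylsilyloxy)pent-2-enoate | COC(=O)C=C(O[Si](C)(C)C)C[C@H](O[Si](C)(C)C)C1=C(C)C[C@H](O[Si](C)(C)C(C)(C)C)CC1(C)C | intermediate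
13 | methyl (5S)-5-[(4S)-4-TBSO-2,6,6-trimethylcyclohex-1-en-1-yl]-5-hydroxy-3-oxopentanoate | COC(=O)CC(=O)C[C@H](O)C1=C(C)C[C@H](O[Si](C)(C)C(C)(C)C)CC1(C)C | intermediate
14 | methyl 2-{2-[(2S)-2-[(4S)-4-TBSO-2,6,6-trimethylcyclohex-1-en-1-yl]-2-(trimethylsilyloxy)ethyl]-1,3-dioxolan-2-yl}acetate | COC(=O)CC1(OCCO1)C[C@H](O[Si](C)(C)C)C2=C(C)C[C@H](O[Si](C)(C)C(C)(C)C)CC2(C)C | intermediate
15 | 2-{2-[(2S)-2-[(4S)-4-TBSO-2,6,6-trimethylcyclohex-1-en-1-yl]-2-hydroxyethyl]-1,3-dioxolan-2-yl}acetic acid | OC(=O)CC1(OCCO1)C[C@H](O)C2=C(C)C[C@H](O[Si](C)(C)C(C)(C)C)CC2(C)C | intermediate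
16 | (7S)-7-[(4S)-4-TBSO-2,6,6-trimethylcyclohex-1-en-1-yl]-1,4,8-trioxaspiro[4.5]decan-9-one | O=C1CC2(OCCO2)C[C@H](O1)C3=C(C)C[C@H](O[Si](C)(C)C(C)(C)C)CC3(C)C | intermediate
17 | (7S)-7-[(4S)-4-TBSO-2,6,6-trimethylcyclohex-1-en-1-yl]-9-(trimethylsilyloxy)-1,4,8-trioxaspiro[4.5]dec-9-ene | C[Si](C)(C)OC1=CC2(OCCO2)C[C@H](O1)C3=C(C)C[C@H](O[Si](C)(C)C(C)(C)C)CC3(C)C | intermediate
18 | trimethylsilyl 2β-TBSO-8,8-(ethylenedioxy)-4,4,10β-trimethyl-Δ5-octalin-9α-carboxylate | O1CCOC12CC=C3C(C)(C)C[C@@H](O[Si](C)(C)C(C)(C)C)C[C@]3(C)[C@@H]2C(=O)O[Si](C)(C)C | intermediate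
19 | 2β-TBSO-8,8-(ethylenedioxy)-4,4,10β-trimethyl-Δ5-octalin-9α-carboxylic acid | O1CCOC12CC=C3C(C)(C)C[C@@H](O[Si](C)(C)C(C)(C)C)C[C@]3(C)[C@@H]2C(=O)O | intermediate
20 | methyl 2β-TBSO-8,8-(ethylenedioxy)-4,4,10β-trimethyl-Δ5-octalin-9α-carboxylate | O1CCOC12CC=C3C(C)(C)C[C@@H](O[Si](C)(C)C(C)(C)C)C[C@]3(C)[C@@H]2C(=O)OC | intermediate
21 | methyl 2β-TBSO-8,8-(ethylenedioxy)-4,4,10β-trimethyl-5α-decalin-9α-carboxylate | O1CCOC12CC[C@H]3C(C)(C)C[C@@H](O[Si](C)(C)C(C)(C)C)C[C@]3(C)[C@@H]2C(=O)OC | intermediate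
22 | methyl 2β-TBSO-4,4,10β-trimethyl-8-oxo-5α-decalin-9α-carboxylate | O=C1CC[C@H]2C(C)(C)C[C@@H](O[Si](C)(C)C(C)(C)C)C[C@]2(C)[C@@H]1C(=O)OC | intermediate
23 | methyl 2β-TBSO-4,4,10β-trimethyl-8-oxo-5α-decalin-9β-carboxylate | O=C1CC[C@H]2C(C)(C)C[C@@H](O[Si](C)(C)C(C)(C)C)C[C@]2(C)[C@H]1C(=O)OC | intermediate
24 | methyl 2β-TBSO-4,4,10β-trimethyl-8-methylene-5α-decalin-9β-carboxylate | C=C1CC[C@H]2C(C)(C)C[C@@H](O[Si](C)(C)C(C)(C)C)C[C@]2(C)[C@H]1C(=O)OC | intermediate
25 | [2β-TBSO-4,4,10β-trimethyl-8-methylene-5α-decalin-9β-yl]methanol | C=C1CC[C@H]2C(C)(C)C[C@@H](O[Si](C)(C)C(C)(C)C)C[C@]2(C)[C@H]1CO | intermediate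
26 | 2β-TBSO-4,4,10β-trimethyl-8-methylene-5α-decalin-9β-carbaldehyde | C=C1CC[C@H]2C(C)(C)C[C@@H](O[Si](C)(C)C(C)(C)C)C[C@]2(C)[C@H]1C=O | intermediate
27 | 9β-(2-methoxyvinyl)-2β-TBSO-4,4,10β-trimethyl-8-methylene-5α-decalin (E/Z) | C=C1CC[C@H]2C(C)(C)C[C@@H](O[Si](C)(C)C(C)(C)C)C[C@]2(C)[C@H]1C=COC | intermediate
28 | 2-[2β-TBSO-4,4,10β-trimethyl-8-methylene-5α-decalin-9β-yl]acetaldehyde | C=C1CC[C@H]2C(C)(C)C[C@@H](O[Si](C)(C)C(C)(C)C)C[C@]2(C)[C@H]1CC=O | intermediate
29 | 2-[2β-TBSO-4,4,10β-trimethyl-8-methylene-5α-decalin-9β-yl]ethanol | C=C1CC[C@H]2C(C)(C)C[C@@H](O[Si](C)(C)C(C)(C)C)C[C@]2(C)[C@H]1CCO | intermediate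
30 | 9β-(2-iodoethyl)-2β-TBSO-4,4,10β-trimethyl-8-methylene-5α-decalin | C=C1CC[C@H]2C(C)(C)C[C@@H](O[Si](C)(C)C(C)(C)C)C[C@]2(C)[C@H]1CCI | intermediate
31 | but-2-ynoic acid | CC#CC(=O)O | starting material
32 | (Z)-3-iodobut-2-enoic acid | C/C(I)=C/C(=O)O | intermediate
33 | 2-(trimethylsilyl)ethyl (Z)-3-iodobut-2-enoate | C/C(I)=C/C(=O)OCC[Si](C)(C)C | intermediate
34 | 2-[2β-TBSO-4,4,10β-trimethyl-8-methylene-5α-decalin-9β-yl]ethylzinc iodide | C=C1CC[C@H]2C(C)(C)C[C@@H](O[Si](C)(C)C(C)(C)C)C[C@]2(C)[C@H]1CC[Zn]I | intermediate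
35 | 2-(trimethylsilyl)ethyl (13Z)-2β-TBSO-labda-8(17),13-dien-15-oate | C=C1CC[C@H]2C(C)(C)C[C@@H](O[Si](C)(C)C(C)(C)C)C[C@]2(C)[C@H]1CC/C(C)=C\C(=O)OCC[Si](C)(C)C | intermediate
36 | (13Z)-2β-hydroxylabda-8(17),13-dien-15-oic acid | C=C1CC[C@H]2C(C)(C)C[C@@H](O)C[C@]2(C)[C@H]1CC/C(C)=C\C(=O)O | intermediate
37 | acetic (13Z)-2β-acetoxylabda-8(17),13-dien-15-oic anhydride | C=C1CC[C@H]2C(C)(C)C[C@@H](OC(C)=O)C[C@]2(C)[C@H]1CC/C(C)=C\C(=O)OC(C)=O | intermediate
38 | (13Z)-2β-acetoxylabda-8(17),13-dien-15-oic acid (CNP0255148.1) | C=C1CC[C@H]2C(C)(C)C[C@@H](OC(C)=O)C[C@]2(C)[C@H]1CC/C(C)=C\C(=O)O | target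

## Step count and risks

Total step count: 26. Longest linear sequence: 22 steps (steps 1–5, 8–21, 24–26, from ketoisophorone).

The three steps most likely to fail:

Step 11 (key step). The lactone enolate may fragment by β-elimination of a ketal oxygen before it is silylated, or on heating the allylic C6–O bond may ionise and eliminate instead of taking part in the rearrangement. The fallback sets out from 13 and returns at 23. Base (K2CO3, MeOH, then mild acid) closes 13 to the ketal-free β-keto δ-lactone F1. Me3SiCl/Et3N gives the 4-silyloxy dihydropyranone F2, and LiN(iPr)2/Me3SiCl then gives the 2,4-bis(trimethylsilyloxy)-2H-pyran F3, a ketene acetal with no β-leaving group whose ring is already boat-shaped. Heating should bring about the same suprafacial C6-to-C10 transfer (a Carroll-type variant) and give the dienyl silyl ester F4. Cold methanolysis gives the Δ5 β-keto acid F5, which is esterified at once (Me3SiCHN2) to the Δ5 β-keto ester F6, where C9 equilibrates to the 9β-ester. Hydrogen-atom-transfer hydrogenation of the Δ5 bond (Mn(dpm)3, PhSiH3, tBuOOH, iPrOH) then gives 23.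

Step 13. The Δ5 bond lies between two quaternary carbons and may not turn over on iridium, or hydrogen may be delivered to the β-face and give the cis-decalin, or the cationic catalyst may cleave the ketal. The fallback sets out from 20 and returns at 21 and makes no new compound. It is a radical hydrogen-atom-transfer hydrogenation (Mn(dpm)3, PhSiH3, tBuOOH, iPrOH, 25 °C): a hydrogen atom adds to C6, and the tertiary C5 radical takes its hydrogen from the open α-face, which leads to the more stable trans ring fusion without any need for the alkene to bind a metal.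

Step 15. Titanium may bind the β-keto ester as an enolate so that methylene transfer stalls, or the new exocyclic alkene may slip into conjugation with the ester during the Lewis-acidic work-up. The fallback sets out from 23 and returns at 25. Re-ketalisation (Me3SiOCH2CH2OSiMe3, Me3SiOTf) gives the 9β-ester ketal F7; LiAlH4 gives the ketal alcohol F8; PPTS in wet acetone gives the β-hydroxy ketone F9, which no longer has a doubly activated C9–H; Wittig methylenation with excess Ph3P=CH2 then gives 25.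

Further compounds
F1 | step 11 | (6S)-6-[(4S)-4-TBSO-2,6,6-trimethylcyclohex-1-en-1-yl]dihydro-2H-pyran-2,4(3H)-dione | O=C1CC(=O)C[C@H](O1)C2=C(C)C[C@H](O[Si](C)(C)C(C)(C)C)CC2(C)C
F2 | step 11 | (6S)-6-[(4S)-4-TBSO-2,6,6-trimethylcyclohex-1-en-1-yl]-4-(trimethylsilyloxy)-5,6-dihydro-2H-pyran-2-one | O=C1C=C(O[Si](C)(C)C)C[C@H](O1)C2=C(C)C[C@H](O[Si](C)(C)C(C)(C)C)CC2(C)C
F3 | step 11 | (2S)-2-[(4S)-4-TBSO-2,6,6-trimethylcyclohex-1-en-1-yl]-4,6-bis(trimethylsilyloxy)-2H-pyran | C[Si](C)(C)OC1=CC(O[Si](C)(C)C)=C[C@H](O1)C2=C(C)C[C@H](O[Si](C)(C)C(C)(C)C)CC2(C)C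
F4 | step 11 | trimethylsilyl 2β-TBSO-4,4,10β-trimethyl-8-(trimethylsilyloxy)-Δ5,7-hexalin-9α-carboxylate | C[Si](C)(C)OC1=CC=C2C(C)(C)C[C@@H](O[Si](C)(C)C(C)(C)C)C[C@]2(C)[C@@H]1C(=O)O[Si](C)(C)C
F5 | step 11 | 2β-TBSO-4,4,10β-trimethyl-8-oxo-Δ5-octalin-9-carboxylic acid | O=C1CC=C2C(C)(C)C[C@@H](O[Si](C)(C)C(C)(C)C)C[C@]2(C)C1C(=O)O
F6 | step 11 | methyl 2β-TBSO-4,4,10β-trimethyl-8-oxo-Δ5-octalin-9β-carboxylate | O=C1CC=C2C(C)(C)C[C@@H](O[Si](C)(C)C(C)(C)C)C[C@]2(C)[C@H]1C(=O)OC
F0 | step 13 | none | none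
F7 | step 15 | methyl 2β-TBSO-8,8-(ethylenedioxy)-4,4,10β-trimethyl-5α-decalin-9β-carboxylate | O1CCOC12CC[C@H]3C(C)(C)C[C@@H](O[Si](C)(C)C(C)(C)C)C[C@]3(C)[C@H]2C(=O)OC
F8 | step 15 | [2β-TBSO-8,8-(ethylenedioxy)-4,4,10β-trimethyl-5α-decalin-9β-yl]methanol | O1CCOC12CC[C@H]3C(C)(C)C[C@@H](O[Si](C)(C)C(C)(C)C)C[C@]3(C)[C@H]2CO
F9 | step 15 | 2β-TBSO-9β-(hydroxymethyl)-4,4,10β-trimethyl-5α-decalin-8-one | O=C1CC[C@H]2C(C)(C)C[C@@H](O[Si](C)(C)C(C)(C)C)C[C@]2(C)[C@H]1CO
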